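# Route to CNP0108778.1 (compound 26) through a Z-diene intramolecular Diels–Alder reaction

## Analysis of the target

- The target 26 is a C30 dimer of two eudesmane units joined through a spiro 3,4-dihydro-2H-pyran. Its ring atoms are O, C11 (spiro, also the α-carbon of the γ-lactone), C13, C13', C11' and C12', with the enol ether double bond at C11'=C12'.
- The unprimed half is the unchanged skeleton of alantolactone: a cis-fused γ-lactone on an octalin with the C5=C6 alkene and the stereocentres C4, C7, C8 and C10. The only new centre there is C11, whose ring oxygen lies on the face of H7 and H8, the convex face of the lactone.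
- The primed half is a cis-fused decalin with an exocyclic methylene on C4', an angular methyl on C10' and the dihydropyran on C7'. H5', the C10' methyl and the C7' substituent all lie on one face (5'S,7'S,10'S).
- Of the eight stereocentres, four come with alantolactone and C11 follows from the shape of the lactone. The difficulty therefore lies in the three centres of the primed decalin and in joining two hindered halves at a quaternary carbon.
- The enol ether and the exocyclic methylene are acid-labile and the lactone is base-sensitive. On the way, any carbonyl on C4' or on the C7' side chain makes C5' or C7' epimerisable.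
- The strategy rests on ring B of the primed decalin (C5' to C10'). C10' and C7' stand 1,4 to each other with C5'–C6' between them, which is the pattern of a Diels–Alder cyclohexene with C10' and C7' as diene termini and C5'=C6' as dienophile.
- Ring A is then the tether, and C4', the future methylene carbon, is the activating carbonyl. A tether that sits cis to the diene on C10' can only give the cis-fused ring system with the C10' methyl, H5' and the C7' group on one face.

## Retrosynthetic reasoning

**Enol ether.** The C11'=C12' enol ether of 26 is the most acid-sensitive bond and is made last. It is traced back to the lactol 24, dehydrated through its anomeric mesylate 25. Only C11'–H can be lost, so no regiochemical question arises, and the step runs under basic conditions.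

**C13–C13' bond.** In 24 (open form 23) the bond between the two halves is cut. This divides the molecule into two C15 pieces, the enal 19 and the iodohydrin 22. The forward reaction is a radical conjugate addition: a C13 radical carrying a β-oxygen does not eliminate, whereas a C13 organometallic would. The C11–O bond is already in place on the small, rigid lactone, so the coupling creates no stereocentre that survives.

**C11–O bond.** Iodohydrin 22 comes from the spiro-epoxide 21 by opening at the primary carbon, and 21 from alantolactone 20 by nucleophilic epoxidation. A nucleophilic oxidant is needed because an electrophilic one would attack C5=C6 first. Closure on the convex face sets C11.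

**C11'–C12' bond.** The enal 19 is cut between C11' and the formyl carbon, back to the enol triflate 18 and the methyl ketone 16. A carbonylation adds the one carbon that is missing, and the kinetic enolate of the methyl ketone gives the 1,1-disubstituted alkene without touching C7'.

**C4'=C15' and C8'–C9'.** Ketone 16 is unmasked from the ketal 15. The exocyclic methylene of 15 is cut to the ketone 14, and 14 is the hydrogenation product of the octalone 13. The order matters: the ring alkene must be saturated before the methylene exists, and the methylene must be installed while the side-chain ketone is still masked.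

**Key disconnection, C5'–C10' and C6'–C7'.** Octalone 13 is opened to the acyclic trienone 12.

- Cutting here removes both rings and all three stereocentres of the primed half at once and leads to an achiral chain.
- The forward intramolecular Diels–Alder reaction has to give cis fusion and the syn C7'/C10' relation, which the 7Z,9E diene geometry dictates.
- It also has to give one enantiomer, which a chiral Lewis acid on the C4' carbonyl has to select.

**C4'–C5' bond.** Trienone 12 comes from the allylic alcohol 11 and this from the aldehyde 10 by addition of a vinyl-metal reagent. Aldehyde 10 is reached from the silyl ether 8 through the alcohol 9. The aldehyde carbon is carried as a silyl ether and not as an acetal, because an acetal could not be hydrolysed selectively next to the dienyl ketal, which ionises at least as easily.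

**C8'–C9' bond.** Diene 8 is cut between the two alkenes into the Z-alkenyl iodide 6 and the vinyl dioxolane 7 (Heck reaction). The quaternary ketal carbon of 7 fixes the regiochemistry and gives the E alkene.

**C1'–C10' bond.** Iodide 6 comes from the bromide 1 and propyne 2 by carbocupration and iodinolysis. Syn addition of the alkylcopper places the chain cis to the metal and so sets the Z geometry on which the key step depends.

## Alternatives that were turned down

**Alternative 1:** The lactone half is taken apart.
- Disconnection: alantolactone A1 is cut at C7–C8, C11–C12 and C12–O and traced to the vinylallene aldehyde A2.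
- Forward key step: an allenic hetero-Pauson–Khand reaction. Mo(CO)6 with DMSO joins the aldehyde carbon, the proximal allene bond and one carbonyl ligand, closing ring B and the α-methylene lactone together.
- For: one step forms two rings and the exocyclic methylene, and it would give access to unnatural lactone analogues.
- Against: A1 is the same compound as 20, an abundant natural product sold as a single enantiomer. Making it would add a multistep sequence to A2. The cyclisation must set C7 and C8 cis to each other and correctly relative to C4 and C10. The vinylallene could also react through its distal bond or as a diene.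
- Comparison: on the lactone half purchase is stronger than any synthesis. The chosen strategy spends its key step on the three stereocentres that cannot be bought, which alternative 1 leaves unsolved.

**Alternative 2:** Ring A of the primed decalin is cut at C4'–C5' and C1'–C10'.
- Disconnection: back to the silyloxy carvone A3 and the bifunctional reagent 5-chloro-2-lithiopent-1-ene A4.
- Forward key step: a methylenecyclohexane annulation. The cuprate from A4 and CuBr·SMe2 adds to the enone anti to the side chain, and the enolate, regenerated with KH, displaces chloride to give the cis-fused decalone A5.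
- For: the absolute configuration comes from the chiral pool with certainty. The all-cis triad follows from anti addition and cis alkylation. The exocyclic methylene and an oxygenated isopropenyl group, one oxidation away from the enal, arrive preformed.
- Against: A5 carries a ketone on C9', next to the quaternary C10', which the target lacks. Its removal in the presence of the exocyclic alkene and the allylic silyl ether costs about three steps (reduction, xanthate, Barton–McCombie) or needs forcing Wolff–Kishner conditions that invite alkene migration. A4 is reached through an organotin precursor, and A3 needs an allylic oxidation sequence.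
- Comparison: this alternative is stronger on absolute control and probably no longer in steps. The chosen strategy offers instead the creation of both rings and all three centres in one catalytic step from an achiral chain, with no surplus functionality to remove, the carbonyl exactly where the methylene is needed, and either enantiomer by choice of catalyst.

**Alternative 3:** The union of the halves is changed.
- Disconnection: the dihydropyran is cut at C11'=C13' of the spiro 3,6-dihydro-2H-pyran A7, which comes from the diene A6.
- Forward key step: ring-closing metathesis with the second-generation Grubbs catalyst (H2IMes)(PCy3)Cl2Ru=CHPh, followed by migration of the ring alkene into conjugation with oxygen.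
- For: the union is neutral and convergent. C11 is fixed beforehand by enolate chemistry, and no radical step is needed.
- Against:
  - A6 requires etherification of a tertiary α-hydroxy lactone with a hindered 2-substituted allyl electrophile and a C-allylation at C11.
  - The metathesis has to engage a 1,1-disubstituted alkene flanked by a secondary carbon while the C4' methylene is an alkene of the same class.
  - The isomerisation catalyst, a metal hydride, would also move the exocyclic C4'=C15' alkene into the ring.
- Comparison: this alternative addresses only the last bonds and still needs a decalin fragment of the same stereochemistry as 19, so it does not replace the key step. As an end-game it is about two steps longer than the radical coupling of 19 with 22 and riskier in chemoselectivity. It would be the better choice only if the radical coupling failed for lack of reactivity.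

Key step: step 7

Remark on the chemistry (assumptions):
- Eudesmane locants are used. Primed locants are the methylene-decalin half, unprimed locants the alantolactone half. The dihydropyran ring is O–C11–C13–C13'–C11'=C12'.
- The enantiomer of the oxazaborolidine in step 7 is chosen so that (4aS,7R,8aR)-13 is formed.

## Steps

Step 1
Reactants: 1 tert-butyl(4-bromobutoxy)dimethylsilane; 2 propyne
Product: 6 (Z)-tert-butyl[(6-iodo-5-methylhex-5-en-1-yl)oxy]dimethylsilane, via Grignard reagent 3 (not isolated), via alkylcopper 4 (not isolated), via alkenylcopper 5 (not isolated)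
Conditions: Mg, Et2O, 35 °C; CuBr·SMe2 (1 equiv), Et2O/Me2S, −45 °C; propyne, −25 °C; I2, −50 → 0 °C
Reagents that add atoms: iodine, II
Why: Carbocupration of a terminal alkyne: the alkylcopper adds syn across propyne with the alkyl group on the internal carbon, and iodinolysis of the alkenylcopper goes with retention, so the chain ends cis to iodine (Z); this geometry later places the tether on the inside of the diene.

Step 2
Reactants: 6 (Z)-tert-butyl[(6-iodo-5-methylhex-5-en-1-yl)oxy]dimethylsilane; 7 2-ethenyl-2-methyl-1,3-dioxolane
Product: 8 tert-butyldimethyl{[(5Z,7E)-5-methyl-8-(2-methyl-1,3-dioxolan-2-yl)octa-5,7-dien-1-yl]oxy}silane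
Conditions: Pd(OAc)2 (5 mol %), Bu4NCl, K2CO3, DMF, 50 °C
Reagents that add atoms: none
Why: Heck reaction under ligand-free phase-transfer conditions: oxidative addition of the alkenyl iodide to zerovalent palladium keeps the Z geometry, insertion is terminal because the inner alkene carbon of 7 bears a quaternary carbon, and syn β-hydride elimination, possible only toward the new bond, gives the E alkene C7'=C8'.

Step 3
Reactants: 8 tert-butyldimethyl{[(5Z,7E)-5-methyl-8-(2-methyl-1,3-dioxolan-2-yl)octa-5,7-dien-1-yl]oxy}silane
Product: 9 (5Z,7E)-5-methyl-8-(2-methyl-1,3-dioxolan-2-yl)octa-5,7-dien-1-ol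
Conditions: Bu4NF, THF, 0 °C → rt
Reagents that add atoms: none
Why: Fluoride cleavage of a primary silyl ether; the ketal and the diene are inert to fluoride, which is why the aldehyde carbon was carried as a silyl ether and not as an acetal.

Step 4
Reactants: 9 (5Z,7E)-5-methyl-8-(2-methyl-1,3-dioxolan-2-yl)octa-5,7-dien-1-ol
Product: 10 (5Z,7E)-5-methyl-8-(2-methyl-1,3-dioxolan-2-yl)octa-5,7-dienal
Conditions: Dess–Martin periodinane, pyridine, CH2Cl2, 0 °C
Reagents that add atoms: none
Why: Dess–Martin oxidation, buffered with pyridine so that the acid-labile dienyl ketal and the Z alkene do not meet free acetic acid.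

Step 5
Reactants: 10 (5Z,7E)-5-methyl-8-(2-methyl-1,3-dioxolan-2-yl)octa-5,7-dienal
Product: 11 racemic (7Z,9E)-7-methyl-10-(2-methyl-1,3-dioxolan-2-yl)deca-1,7,9-trien-3-ol
Conditions: CH2=CHMgBr, THF, −78 °C; aqueous work-up
Reagents that add atoms: vinylmagnesium bromide, C=C[Mg]Br
Why: 1,2-Addition of a vinyl Grignard reagent to the aldehyde forms C4'–C5'; the carbinol centre is formed as a racemate and is removed in step 6.

Step 6
Reactants: 11 racemic (7Z,9E)-7-methyl-10-(2-methyl-1,3-dioxolan-2-yl)deca-1,7,9-trien-3-ol
Product: 12 (7Z,9E)-7-methyl-10-(2-methyl-1,3-dioxolan-2-yl)deca-1,7,9-trien-3-one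
Conditions: Dess–Martin periodinane, pyridine, CH2Cl2, 0 °C; used at once
Reagents that add atoms: none
Why: Dess–Martin oxidation of the allylic alcohol to the vinyl ketone under buffered, non-nucleophilic conditions; 12 is kept cold and used directly so that neither polymerisation nor uncatalysed cycloaddition intervenes.

Step 7
Reactants: 12 (7Z,9E)-7-methyl-10-(2-methyl-1,3-dioxolan-2-yl)deca-1,7,9-trien-3-one
Product: 13 (4aS,7R,8aR)-4a-methyl-7-(2-methyl-1,3-dioxolan-2-yl)-3,4,4a,7,8,8a-hexahydronaphthalen-1(2H)-one
Conditions: 3,3-diphenyl-1-(2-methylphenyl)tetrahydro-1H,3H-pyrrolo[1,2-c][1,3,2]oxazaborole (20 mol %, the enantiomer that gives the 4aS,7R,8aR product), Tf2NH (17 mol %), CH2Cl2, −78 → −20 °C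
Reagents that add atoms: none
Why: The cationic oxazaborolidine binds the C4' carbonyl of 12 and lowers the LUMO of the vinyl ketone, which adds across the diene C10'=C9'–C8'=C7' in a concerted, asynchronous [4+2] cycloaddition that forms C6'–C7' and C5'–C10'. The closest known reaction types are the Lewis-acid-catalysed type 1 intramolecular Diels–Alder reaction of 1,7,9-decatrien-3-ones and, for absolute control, the enantioselective intermolecular, intramolecular and transannular Diels–Alder reactions of enones and enals under cationic oxazaborolidine catalysis. Ring B closes as the cyclohexene of the cycloaddition, and ring A closes as a six-membered ring through the C1'–C3' tether and the C4' carbonyl, fused along C5'–C10'. C10' and C7' are set relative to each other by suprafacial addition to a diene whose two outside groups, the C10' methyl and the ketal carbon on C7', must end cis. C5' is set relative to C10' by the tether, which sits on the inside (Z) position of C10' and can reach the dienophile only with the carbonyl exo, so the fusion is cis with H5' syn to the C10' methyl. The absolute configuration is decided at C5' by the catalyst: with boron bound syn to the vinyl group and the s-trans enone held over an aryl ring by an α-C–H···O contact, the chosen enantiomer has to leave open the Si face of C5', which leads to (4aS,7R,8aR)-13. The step therefore needs only enantiofacial selectivity, since the 7Z,9E geometry of the diene secures the relative configuration. The slight excess of oxazaborolidine over Tf2NH keeps free acid away from the dienyl ketal.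

Step 8
Reactants: 13 (4aS,7R,8aR)-4a-methyl-7-(2-methyl-1,3-dioxolan-2-yl)-3,4,4a,7,8,8a-hexahydronaphthalen-1(2H)-one
Product: 14 (4aS,7S,8aR)-4a-methyl-7-(2-methyl-1,3-dioxolan-2-yl)octahydronaphthalen-1(2H)-one
Conditions: H2 (1 atm), Pd/C (10 wt %), EtOAc, rt
Reagents that add atoms: none
Why: Heterogeneous hydrogenation of the only alkene, a cis-disubstituted ring alkene; no stereocentre is made or touched, and the neutral medium leaves the epimerisable C5' alone (the descriptor at C7 changes only because the priorities change).

Step 9
Reactants: 14 (4aS,7S,8aR)-4a-methyl-7-(2-methyl-1,3-dioxolan-2-yl)octahydronaphthalen-1(2H)-one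
Product: 15 2-methyl-2-[(2S,4aS,8aS)-4a-methyl-8-methylidenedecahydronaphthalen-2-yl]-1,3-dioxolane
Conditions: Zn, CH2Br2, TiCl4, THF, 0–5 °C (reagent pre-formed); then 14, CH2Cl2, 0 °C → rt
Reagents that add atoms: dibromomethane, BrCBr
Why: Takai–Lombardo methylenation: the non-basic zinc/titanium methylene reagent olefinates hindered, enolisable ketones without enolisation, so the cis fusion at C5' is kept; the saturated dioxolane should be tolerated.

Step 10
Reactants: 15 2-methyl-2-[(2S,4aS,8aS)-4a-methyl-8-methylidenedecahydronaphthalen-2-yl]-1,3-dioxolane
Product: 16 1-[(2S,4aS,8aS)-4a-methyl-8-methylidenedecahydronaphthalen-2-yl]ethan-1-one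
Conditions: pyridinium p-toluenesulfonate (cat.), acetone/H2O, 40 °C
Reagents that add atoms: water, O
Why: Mild acid-catalysed hydrolysis of the dioxolane; the weak acid should neither isomerise the exocyclic alkene nor enolise the new ketone toward C7' at a rate that matters.

Step 11
Reactants: 16 1-[(2S,4aS,8aS)-4a-methyl-8-methylidenedecahydronaphthalen-2-yl]ethan-1-one
Product: 18 1-[(2S,4aS,8aS)-4a-methyl-8-methylidenedecahydronaphthalen-2-yl]ethenyl trifluoromethanesulfonate, via potassium enolate 17 (not isolated)
Conditions: KN(SiMe3)2, THF, −78 °C (16 added to the base); PhNTf2, −78 → 0 °C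
Reagents that add atoms: N-phenylbis(trifluoromethanesulfonimide), O=S(=O)(N(c1ccccc1)S(=O)(=O)C(F)(F)F)C(F)(F)F
Why: Kinetic deprotonation of the methyl group by a hindered amide base, with inverse addition so that no proton exchange can epimerise C7', and O-sulfonylation of the terminal enolate give the 1,1-disubstituted enol triflate.

Step 12
Reactants: 18 1-[(2S,4aS,8aS)-4a-methyl-8-methylidenedecahydronaphthalen-2-yl]ethenyl trifluoromethanesulfonate
Product: 19 2-[(2S,4aS,8aS)-4a-methyl-8-methylidenedecahydronaphthalen-2-yl]prop-2-enal
Conditions: Pd(PPh3)4 (5 mol %), CO (3 atm), LiCl, Bu3SnH (syringe pump), THF, 50 °C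
Reagents that add atoms: carbon monoxide, [C-]#[O+]
Why: Palladium-catalysed reductive carbonylation (formylation): oxidative addition of the enol triflate to zerovalent palladium, CO insertion and hydride transfer from the tin hydride to the acylpalladium give the 2-substituted acrolein; slow addition of the hydride under CO pressure suppresses direct reduction.

Step 13
Reactants: 20 (+)-alantolactone
Product: 21 11α,13-epoxy-11,13-dihydroalantolactone (spiro-oxirane with the oxygen on C11 cis to H7)
Conditions: t-BuOOH, n-BuLi, THF, −78 → −20 °C
Reagents that add atoms: tert-butyl hydroperoxide, CC(C)(C)OO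
Why: Nucleophilic (Weitz–Scheffer-type) epoxidation with lithium tert-butyl peroxide attacks only the electron-poor exocyclic alkene and leaves C5=C6 alone; the enolate closes the oxirane on the convex face of the cis-fused lactone, so the oxygen on C11 ends cis to H7.

Step 14
Reactants: 21 11α,13-epoxy-11,13-dihydroalantolactone
Product: 22 11α-hydroxy-13-iodo-11,13-dihydroalantolactone
Conditions: LiI, AcOH, THF, 0 °C → rt
Reagents that add atoms: lithium iodide, [Li+].[I-]
Why: Acid-assisted SN2 opening of the epoxide by iodide at the primary carbon C13 (C11 is quaternary and α to the carbonyl); C11 is not touched and keeps its configuration.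

Step 15
Reactants: 19 2-[(2S,4aS,8aS)-4a-methyl-8-methylidenedecahydronaphthalen-2-yl]prop-2-enal; 22 11α-hydroxy-13-iodo-11,13-dihydroalantolactone
Product: 24 spiro lactol (2-hydroxytetrahydropyran spiro-fused at C11 of the lactone through O and C13 and carrying the decalin on C11'; mixture of epimers at C11' and C12'), via open-chain hydroxy aldehyde 23 (not isolated)
Conditions: 22 (1.5 equiv), (Me3Si)3SiH (syringe pump), AIBN (cat.), benzene, 80 °C
Reagents that add atoms: none
Why: Giese reaction: the silyl radical abstracts iodine from 22, the nucleophilic primary C13 radical adds to the CH2 terminus (C13') of the electron-poor enal and the α-formyl radical takes hydrogen from the silane; the δ-hydroxy aldehyde 23 closes to the six-membered lactol, and the mixed centres C11' and C12' both become trigonal in step 16.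

Step 16
Reactants: 24 spiro lactol
Product: 26 CNP0108778.1 (spiro 3,4-dihydro-2H-pyran with the C11'=C12' enol ether; ring oxygen on C11 cis to H7; decalin 5'S,7'S,10'S), via anomeric mesylate 25 (not isolated)
Conditions: MsCl, Et3N, CH2Cl2, 0 → 40 °C
Reagents that add atoms: none
Why: Dehydration of a lactol through its anomeric sulfonate: the mesylate ionises to the oxocarbenium ion, which can lose a proton only from C11' and gives the C11'=C12' enol ether; base is present throughout, so the enol ether and the exocyclic alkene do not meet acid, and no stereocentre is touched.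

## Compound list

1 | tert-butyl(4-bromobutoxy)dimethylsilane | CC(C)(C)[Si](C)(C)OCCCCBr | starting material
2 | propyne | CC#C | starting material
3 | [4-(tert-butyldimethylsilyloxy)butyl]magnesium bromide (not isolated) | CC(C)(C)[Si](C)(C)OCCCC[Mg]Br | intermediate
4 | [4-(tert-butyldimethylsilyloxy)butyl]copper, as its MgBr2 complex (not isolated) | CC(C)(C)[Si](C)(C)OCCCC[Cu] | intermediate
5 | (Z)-[6-(tert-butyldimethylsilyloxy)-2-methylhex-1-en-1-yl]copper (not isolated) | CC(C)(C)[Si](C)(C)OCCCC/C(C)=C\[Cu] | intermediate
6 | (Z)-tert-butyl[(6-iodo-5-methylhex-5-en-1-yl)oxy]dimethylsilane | CC(C)(C)[Si](C)(C)OCCCC/C(C)=C\I | intermediate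
7 | 2-ethenyl-2-methyl-1,3-dioxolane | CC1(C=C)OCCO1 | starting material
8 | tert-butyldimethyl{[(5Z,7E)-5-methyl-8-(2-methyl-1,3-dioxolan-2-yl)octa-5,7-dien-1-yl]oxy}silane | CC(C)(C)[Si](C)(C)OCCCC/C(C)=C\C=C\C1(C)OCCO1 | intermediate
9 | (5Z,7E)-5-methyl-8-(2-methyl-1,3-dioxolan-2-yl)octa-5,7-dien-1-ol | OCCCC/C(C)=C\C=C\C1(C)OCCO1 | intermediate
10 | (5Z,7E)-5-methyl-8-(2-methyl-1,3-dioxolan-2-yl)octa-5,7-dienal | O=CCCC/C(C)=C\C=C\C1(C)OCCO1 | intermediate
11 | racemic (7Z,9E)-7-methyl-10-(2-methyl-1,3-dioxolan-2-yl)deca-1,7,9-trien-3-ol | C=CC(O)CCC/C(C)=C\C=C\C1(C)OCCO1 | intermediate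
12 | (7Z,9E)-7-methyl-10-(2-methyl-1,3-dioxolan-2-yl)deca-1,7,9-trien-3-one | C=CC(=O)CCC/C(C)=C\C=C\C1(C)OCCO1 | intermediate
13 | (4aS,7R,8aR)-4a-methyl-7-(2-methyl-1,3-dioxolan-2-yl)-3,4,4a,7,8,8a-hexahydronaphthalen-1(2H)-one | O=C1CCC[C@@]2(C)C=C[C@H](C3(C)OCCO3)C[C@@H]12 | intermediate
14 | (4aS,7S,8aR)-4a-methyl-7-(2-methyl-1,3-dioxolan-2-yl)octahydronaphthalen-1(2H)-one | O=C1CCC[C@@]2(C)CC[C@H](C3(C)OCCO3)C[C@@H]12 | intermediate
15 | 2-methyl-2-[(2S,4aS,8aS)-4a-methyl-8-methylidenedecahydronaphthalen-2-yl]-1,3-dioxolane | C=C1CCC[C@@]2(C)CC[C@H](C3(C)OCCO3)C[C@@H]12 | intermediate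
16 | 1-[(2S,4aS,8aS)-4a-methyl-8-methylidenedecahydronaphthalen-2-yl]ethan-1-one | C=C1CCC[C@@]2(C)CC[C@H](C(C)=O)C[C@@H]12 | intermediate
17 | potassium 1-[(2S,4aS,8aS)-4a-methyl-8-methylidenedecahydronaphthalen-2-yl]ethen-1-olate (not isolated) | C=C1CCC[C@@]2(C)CC[C@H](C(=C)[O-])C[C@@H]12.[K+] | intermediate
18 | 1-[(2S,4aS,8aS)-4a-methyl-8-methylidenedecahydronaphthalen-2-yl]ethenyl trifluoromethanesulfonate | C=C1CCC[C@@]2(C)CC[C@H](C(=C)OS(=O)(=O)C(F)(F)F)C[C@@H]12 | intermediate
19 | 2-[(2S,4aS,8aS)-4a-methyl-8-methylidenedecahydronaphthalen-2-yl]prop-2-enal | C=C1CCC[C@@]2(C)CC[C@H](C(=C)C=O)C[C@@H]12 | intermediate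
20 | (+)-alantolactone | C=C1C(=O)O[C@@H]2C[C@@]3(C)CCC[C@H](C)C3=C[C@@H]21 | starting material
21 | 11α,13-epoxy-11,13-dihydroalantolactone | C1O[C@]12C(=O)O[C@@H]3C[C@@]4(C)CCC[C@H](C)C4=C[C@@H]32 | intermediate
22 | 11α-hydroxy-13-iodo-11,13-dihydroalantolactone | O[C@@]1(CI)C(=O)O[C@@H]2C[C@@]3(C)CCC[C@H](C)C3=C[C@@H]21 | intermediate
23 | 11α-hydroxy-13-{3-oxo-2-[(2S,4aS,8aS)-4a-methyl-8-methylidenedecahydronaphthalen-2-yl]propyl}-11,13-dihydroalantolactone, epimers at C11' (not isolated) | C=C1CCC[C@@]2(C)CC[C@H](C(C=O)CC[C@]3(O)C(=O)O[C@@H]4C[C@@]5(C)CCC[C@H](C)C5=C[C@@H]43)C[C@@H]12 | intermediate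
24 | spiro lactol (12'-hydroxy-11',12'-dihydro form of 26), epimers at C11' and C12' | C=C1CCC[C@@]2(C)CC[C@H](C3C(O)O[C@@]4(CC3)C(=O)O[C@@H]3C[C@@]5(C)CCC[C@H](C)C5=C[C@@H]34)C[C@@H]12 | intermediate
25 | C12' methanesulfonate of lactol 24 (not isolated) | C=C1CCC[C@@]2(C)CC[C@H](C3C(OS(C)(=O)=O)O[C@@]4(CC3)C(=O)O[C@@H]3C[C@@]5(C)CCC[C@H](C)C5=C[C@@H]34)C[C@@H]12 | intermediate
26 | CNP0108778.1 | C=C1CCC[C@@]2(C)CC[C@H](C3=CO[C@@]4(CC3)C(=O)O[C@@H]3C[C@@]5(C)CCC[C@H](C)C5=C[C@@H]34)C[C@@H]12 | target

## Step count and least certain steps

Total step count: 16. Longest linear sequence: 14 steps (steps 1 to 12, then 15 and 16). The lactone branch (steps 13 and 14) joins at step 15.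

**Step 7 (key step).**
- Most likely failures:
  - Weak enantiofacial discrimination, because a vinyl ketone bound at one point with its tether exo need not sit in the catalyst pocket as simple enones do.
  - Slow turnover at the terminally disubstituted Z-diene, which gives time for ionisation of the dienyl ketal by the Lewis acid.
  - Uncatalysed background cycloaddition, which can also compete when turnover is slow.
- Fallback, setting out from 12 and returning at 13: Me2AlCl (1.1 equiv, CH2Cl2, −78 → −20 °C) should give the racemic cis-octalone F1. LiBH(s-Bu)3 reduces it to the racemic alcohol F2. Esterification with (S)-O-methylmandelic acid (DCC, DMAP) gives two diastereomeric esters, which are separated by chromatography and assigned by the mandelate shift differences or by X-ray. The ester of the (4aS,7R,8aR) series F3 is cleaved with K2CO3 in MeOH to the single-enantiomer alcohol F4, and Dess–Martin oxidation returns to 13.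

**Step 15.**
- Most likely failures: premature reduction of the C13 radical by the silane before it meets the hindered enal, and loss of the enal by hydrosilylation or oligomerisation.
- Fallback, setting out from 19 and 20 and returning directly at 26 (steps 13 to 16 are then not needed): thermal hetero-Diels–Alder reaction in which 19 acts as the 1-oxadiene and the exocyclic alkene of 20 as the 2π partner. This is the cross version of the known thermal dimerisation of α-methylene carbonyl compounds, in which oxygen bonds to the carbonyl-bearing carbon. Conditions: excess 20, concentrated toluene with a radical inhibitor, 110–140 °C, sealed tube. Approach on the convex face of the lactone gives the same C11 configuration. Its own weakness is self-dimerisation of 19. This fallback makes no new compound.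

**Step 12.**
- Most likely failures: hydride capture by the alkenylpalladium before CO insertion, or conjugate reduction of the product enal by the tin hydride.
- Fallback, setting out from 16 and returning at 19: condensation with 2,4,6-triisopropylbenzenesulfonyl hydrazide gives the hydrazone F5. A Shapiro reaction (n-BuLi, 2.2 equiv, THF, −78 → 0 °C) deprotonates the methyl side and gives the alkenyllithium F6, which is formylated with DMF.

**Step 2.**
- Most likely failures: sluggish insertion into the hindered, unactivated alkene, and partial Z to E isomerisation of the trisubstituted alkene through re-addition of palladium hydride.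
- Fallback, setting out from 6 and returning at 8: 2-ethynyl-2-methyl-1,3-dioxolane F7 (from but-3-yn-2-one and ethylene glycol) is hydroborated with pinacolborane (Cp2Zr(H)Cl cat.) to the E-alkenylboronate F8. Suzuki–Miyaura coupling of F8 with 6 (Pd(PPh3)4, aqueous K3PO4, THF) should go with retention at both alkenes.

**Step 9.**
- Most likely failures: cleavage of the dioxolane by the titanium and zinc halides of the reagent, or incomplete conversion of the hindered ketone.
- Fallback, setting out from 14 and returning at 15: Peterson olefination. Me3SiCH2MgCl with CeCl3 (THF, −78 → 0 °C), which does not enolise, gives the β-hydroxysilane F9, and KH in THF eliminates it to the methylene compound.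

## Further compounds

F1 | step 7 | racemic (4aS*,7R*,8aR*)-4a-methyl-7-(2-methyl-1,3-dioxolan-2-yl)-3,4,4a,7,8,8a-hexahydronaphthalen-1(2H)-one (racemate of 13) | O=C1CCC[C@@]2(C)C=C[C@H](C3(C)OCCO3)C[C@@H]12
F2 | step 7 | racemic (4aS*,7R*,8aR*)-4a-methyl-7-(2-methyl-1,3-dioxolan-2-yl)-1,2,3,4,4a,7,8,8a-octahydronaphthalen-1-ol (carbinol centre as formed) | OC1CCC[C@@]2(C)C=C[C@H](C3(C)OCCO3)C[C@@H]12
F3 | step 7 | (4aS,7R,8aR)-4a-methyl-7-(2-methyl-1,3-dioxolan-2-yl)-1,2,3,4,4a,7,8,8a-octahydronaphthalen-1-yl (S)-methoxy(phenyl)acetate | CO[C@H](C(=O)OC1CCC[C@@]2(C)C=C[C@H](C3(C)OCCO3)C[C@@H]12)c1ccccc1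
F4 | step 7 | (4aS,7R,8aR)-4a-methyl-7-(2-methyl-1,3-dioxolan-2-yl)-1,2,3,4,4a,7,8,8a-octahydronaphthalen-1-ol (single enantiomer) | OC1CCC[C@@]2(C)C=C[C@H](C3(C)OCCO3)C[C@@H]12
F0 | step 15 | none | none
F5 | step 12 | (E)-2,4,6-triisopropylbenzenesulfonyl hydrazone of 16 | C=C1CCC[C@@]2(C)CC[C@H](/C(C)=N/NS(=O)(=O)c3c(C(C)C)cc(C(C)C)cc3C(C)C)C[C@@H]12
F6 | step 12 | {1-[(2S,4aS,8aS)-4a-methyl-8-methylidenedecahydronaphthalen-2-yl]ethenyl}lithium | C=C1CCC[C@@]2(C)CC[C@H](C(=C)[Li])C[C@@H]12
F7 | step 2 | 2-ethynyl-2-methyl-1,3-dioxolane | C#CC1(C)OCCO1
F8 | step 2 | (E)-2-methyl-2-[2-(4,4,5,5-tetramethyl-1,3,2-dioxaborolan-2-yl)ethenyl]-1,3-dioxolane | CC1(/C=C/B2OC(C)(C)C(C)(C)O2)OCCO1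
F9 | step 9 | (4aS,7S,8aR)-4a-methyl-7-(2-methyl-1,3-dioxolan-2-yl)-1-[(trimethylsilyl)methyl]decahydronaphthalen-1-ol (carbinol centre as formed) | C[Si](C)(C)CC1(O)CCC[C@@]2(C)CC[C@H](C3(C)OCCO3)C[C@@H]12
A1 | alternative 1 | alantolactone | C=C1C(=O)O[C@@H]2C[C@@]3(C)CCC[C@H](C)C3=C[C@@H]21
A2 | alternative 1 | vinylallene aldehyde, 2-[2-(buta-2,3-dien-1-ylidene)-1,3-dimethylcyclohexyl]acetaldehyde | O=CC[C@@]1(C)CCC[C@H](C)/C1=C/C=C=C
A3 | alternative 2 | (R)-5-[3-(tert-butyldimethylsilyloxy)prop-1-en-2-yl]-2-methylcyclohex-2-en-1-one (silyloxy carvone) | CC1=CC[C@@H](C(=C)CO[Si](C)(C)C(C)(C)C)CC1=O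
A4 | alternative 2 | 5-chloro-2-lithiopent-1-ene | C=C([Li])CCCCl
A5 | alternative 2 | cis-fused methylene decalone | C=C1CCC[C@@]2(C)C(=O)C[C@H](C(=C)CO[Si](C)(C)C(C)(C)C)C[C@@H]12
A6 | alternative 3 | metathesis diene (11-allyl-11-O-(2-decalinylallyl) lactone) | C=C1CCC[C@@]2(C)CC[C@H](C(=C)CO[C@@]3(CC=C)C(=O)O[C@@H]4C[C@@]5(C)CCC[C@H](C)C5=C[C@@H]43)C[C@@H]12
A7 | alternative 3 | spiro 3,6-dihydro-2H-pyran | C=C1CCC[C@@]2(C)CC[C@H](C3=CC[C@]4(OC3)C(=O)O[C@@H]5C[C@@]6(C)CCC[C@H](C)C6=C[C@@H]54)C[C@@H]12
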